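Clerodane numbering is used throughout. The plan cuts ring B at C8–C9 and the ring fusion at C5–C10 in one stroke. It exploits that C5 lies between the C6 oxygen and the C19 carboxyl carbon, and C9 next to C11: C5–C6–C7–C8 is the enolate of a crotonyl β-keto ester, C9=C10 a tiglate. One anionic double Michael reaction (formal [4+2]) of this open-chain precursor closes rings A and B and sets C5, C9 (both quaternary) and C10 from the single C1 silyloxy stereocentre. The precursor comes from methyl geranate in five steps; C8 is corrected afterwards through the enone, and the C4=C18 methylene becomes the chlorohydrin.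

Key step: step 6

Assumption: 4, 26 and 30 are taken as catalogue compounds. Clerodane numbers are also used for the open-chain intermediates, and centres formed as inconsequential mixtures (C5/C6 in 10, C5 in 11, the enol ether geometry in 23) are left undefined in the SMILES.

Step 1
Reactants: 1 methyl (E)-geranate
Product: 3 methyl (2E)-3-methyl-6-oxohex-2-enoate, via secondary ozonide 2 (not isolated)
Conditions: O3 (1.0 equiv), CH2Cl2, −78 °C; then Me2S, −78 °C → rt
Reagents that add atoms: ozone, [O-][O+]=O
Why: Ozonolysis with reductive work-up: the electron-rich isopropylidene alkene should react far faster than the ester-conjugated alkene, so one equivalent of ozone unveils the aldehyde carbon that becomes C1 and creates no stereocentre.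

Step 2
Reactants: 3 methyl (2E)-3-methyl-6-oxohex-2-enoate; 4 ethyl (2E)-3-iodo-2-methylprop-2-enoate
Product: 6 1-ethyl 9-methyl (2E,4R,7E)-4-hydroxy-2,7-dimethylnona-2,7-dienedioate, via alkenylchromium(III) dichloride 5 (not isolated)
Conditions: CrCl2 (3 equiv), NiCl2 (2 mol %), chiral oxazoline–sulfonamide ligand (3.3 equiv, the antipode that delivers the 1R alcohol), Et3N (3.3 equiv), THF, rt
Reagents that add atoms: none
Why: Nozaki–Hiyama–Kishi coupling: the alkenylchromium species adds only to the aldehyde, keeps the E geometry and tolerates both esters, and the chiral ligand on chromium sets C1 as R by reagent control.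

Step 3
Reactants: 6 allylic alcohol
Product: 7 (4R)-tert-butyldimethylsilyl ether of 6
Conditions: TBSCl, imidazole, DMF, rt
Reagents that add atoms: tert-butyldimethylsilyl chloride, CC(C)(C)[Si](C)(C)Cl
Why: Standard silylation of a secondary allylic alcohol, giving a group that is not a leaving group towards any later enolate and that acts as the bulky control element at C1.

Step 4
Reactants: 7 TBS ether; 8 (E)-crotonaldehyde
Product: 10 deconjugated aldol adduct (C4=C18 methylene and C6 carbinol), via lithium dienolate 9 (not isolated)
Conditions: LDA (1.1 equiv), THF–DMPU, −78 °C; then 8, −78 °C; AcOH quench at −78 °C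
Reagents that add atoms: none
Why: Deconjugative aldol addition: LDA removes a proton from the methyl group cis to the methyl ester (C18), the lithium dienolate reacts at its α-carbon C5 with the aldehyde carbonyl and so moves the alkene to C4=C18, while the tiglate has no γ-hydrogen syn to its carbonyl; C5 and C6 form as a mixture that steps 5 and 6 erase.

Step 5
Reactants: 10 aldol adduct
Product: 11 crotonyl β-keto ester (cyclisation precursor)
Conditions: Dess–Martin periodinane, CH2Cl2, 0 °C → rt; used without chromatography
Reagents that add atoms: none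
Why: Dess–Martin oxidation of the allylic carbinol proceeds under near-neutral conditions that touch neither the alkenes nor the silyl ether and gives the enolisable β-keto ester in which C5 is configurationally labile.

Step 6
Reactants: 11 crotonyl β-keto ester
Product: 15 trans-decalin 6-trimethylsilyl enol ether (8β-methyl), via acyclic potassium enolate 12 (not isolated), via monocyclic ester enolate 13 (not isolated), via bicyclic potassium enolate 14 (not isolated)
Conditions: KHMDS (1.05 equiv), THF (0.005 M), −78 °C → rt; then TMSCl, −78 → 0 °C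
Reagents that add atoms: trimethylsilyl chloride, C[Si](C)(C)Cl
Why: Intramolecular double Michael reaction, i.e. the anionic formal [4+2] cycloaddition known for Nazarov-type β-keto ester enolates and enoates: enolate 12 adds through C5 to C10 of the tiglate, the ester enolate 13 released adds through C9 to C8 of the crotonyl ketone, and TMSCl traps enolate 14 on oxygen. Ring A closes 6-(enolexo)-exo-trig through a chair, ring B 6-(enolexo)-endo-trig through the boat-like Diels–Alder-type array that keeps the enone conjugated. C10 is controlled by C1: A(1,3) strain with the C20 methyl group holds H1 in the alkene plane, C5 attacks anti to the pseudo-equatorial OTBS group, and H1 and H10 become trans-diaxial. C5 is selected because the first addition is reversible and only the epimer with the crotonyl group equatorial and the C19 ester axial reaches C8 with C4 in the unstrained outside position, which gives the trans-decalin, while C9 follows from the endo, potassium-bridged ester enolate that places C11 syn to H10 and C20 axial. C8 follows from the E-enone and should come out with C17 β (axial), the one centre that steps 7 and 8 invert. The step needs attack through C5 rather than C18 of the extended enolate and cyclisation rather than oligomerisation: alkali-metal dienolates react at the α-carbon, a C18 adduct cannot undergo the second addition and reverts, and high dilution favours ring closure.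

Step 7
Reactants: 15 TMS enol ether
Product: 16 Δ7-en-6-one
Conditions: Pd(OAc)2 (1.1 equiv), MeCN, rt
Reagents that add atoms: none
Why: Saegusa–Ito oxidation: because C5 is quaternary the oxo-π-allylpalladium species can eliminate only towards C8, which gives the C7=C8 enone, removes the wrong C8 centre and leaves the isolated methylene untouched.

Step 8
Reactants: 16 enone
Product: 18 saturated 6-ketone (8α-methyl), via lithium enolate 17 (not isolated)
Conditions: Li (2.5 equiv), NH3(l)–THF, t-BuOH (1 equiv), −78 °C, 10 min; then solid NH4Cl
Reagents that add atoms: none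
Why: Dissolving-metal enone reduction: the β-carbon C8 is protonated along the axial (β) direction that overlaps with the enolate, which puts C17 equatorial (α), and a near-stoichiometric amount of lithium spares the 1,1-disubstituted alkene, the two hindered esters and the silyl ether.

Step 9
Reactants: 18 keto diester
Product: 19 6α,11,19-triol
Conditions: LiAlH4 (excess), THF, 0 → 50 °C; aqueous NaOH work-up
Reagents that add atoms: none
Why: Hydride reduction of both esters and the ketone in one operation, in which hydride reaches C6 along the open axial β trajectory (the α side is blocked by the axial C19 group) and gives the equatorial 6α-alcohol.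

Step 10
Reactants: 19 triol
Product: 20 4α,18-epoxy triol
Conditions: VO(acac)2 (5 mol %), t-BuOOH (1.5 equiv), CH2Cl2, 0 °C → rt
Reagents that add atoms: tert-butyl hydroperoxide, CC(C)(C)OO
Why: Hydroxyl-directed vanadium-catalysed epoxidation: the homoallylic C19 (and C6) alkoxide on the α face delivers the peroxide oxygen to the α face of the only alkene, which sets C4 with oxygen α and C18 β against the intrinsic steric bias.

Step 11
Reactants: 20 epoxy triol
Product: 21 6,19-acetonide
Conditions: 2,2-dimethoxypropane, PPTS (5 mol %), CH2Cl2, rt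
Reagents that add atoms: 2,2-dimethoxypropane, COC(C)(C)OC
Why: Transketalisation: only the 6α,19-diol can form a six-membered 1,3-dioxane, which leaves the C11 hydroxyl free, and the weak acid should spare the epoxide, whose opening by O6 or O19 would be a disfavoured 5-endo process.

Step 12
Reactants: 21 acetonide alcohol
Product: 22 C11 aldehyde
Conditions: Dess–Martin periodinane, pyridine, CH2Cl2, 0 °C → rt
Reagents that add atoms: none
Why: Buffered Dess–Martin oxidation of the neopentyl primary alcohol gives a non-enolisable aldehyde without harm to epoxide, acetonide or silyl ether.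

Step 13
Reactants: 22 aldehyde
Product: 23 methyl enol ether (C11=C12)
Conditions: Ph3P+CH2OMe Cl−, t-BuOK, THF, 0 °C → rt
Reagents that add atoms: (methoxymethyl)triphenylphosphonium chloride, COC[P+](c1ccccc1)(c1ccccc1)c1ccccc1.[Cl-]
Why: Wittig reaction with the small and reactive methoxymethylene ylide is the standard one-carbon homologation of hindered neopentyl aldehydes and brings in C12, the alkene geometry being irrelevant.

Step 14
Reactants: 23 enol ether
Product: 24 18-chloro-4α,6α,19-triol 12-aldehyde
Conditions: conc. HCl (5 equiv), THF–H2O (9:1), 0 °C → rt, stopped as soon as the acetonide is consumed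
Reagents that add atoms: hydrogen chloride, Cl; water, O
Why: One acid treatment opens the protonated spiro-epoxide with chloride at the primary C18 (SN2 opening, C4–O bond and configuration retained), hydrolyses the enol ether to the C12 aldehyde and cleaves the acetonide, while the congested secondary TBS ether at C1 should outlast these faster reactions.

Step 15
Reactants: 24 chlorohydrin diol aldehyde
Product: 25 6α,19-diacetate
Conditions: Ac2O, pyridine, DMAP (cat.), CH2Cl2, 0 °C → rt
Reagents that add atoms: acetic anhydride, CC(=O)OC(C)=O
Why: Nucleophile-catalysed acetylation esterifies the primary and the secondary hydroxyl but not the hindered tertiary C4 hydroxyl, and the mild amine base does not re-close the chlorohydrin.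

Step 16
Reactants: 25 diacetate aldehyde; 26 4-bromofuran-2(5H)-one
Product: 28 (12S)-carbinol bearing the butenolide, via butenolidylchromium(III) dichloride 27 (not isolated)
Conditions: CrCl2 (4 equiv), NiCl2 (2 mol %), chiral oxazoline–sulfonamide ligand (the antipode that delivers the 12S alcohol), Et3N, THF, rt
Reagents that add atoms: none
Why: Nozaki–Hiyama–Kishi coupling of a cyclic β-halo acrylate, the same class as β-iodoacrylates: it installs C13–C16 directly at the butenolide oxidation level, tolerates acetates, the alkyl chloride and the free tertiary alcohol, and the ligand sets C12 as S by reagent control.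

Step 17
Reactants: 28 silyl ether
Product: 29 1β,12-diol
Conditions: HF·pyridine, pyridine, THF, 0 °C → rt
Reagents that add atoms: none
Why: Fluoride-mediated desilylation under slightly acidic conditions frees the C1 hydroxyl without the basic medium that would re-close the chlorohydrin or shift acetates.

Step 18
Reactants: 29 diol; 30 (S)-2-methylbutanoic anhydride
Product: 31 ajugaciliatin A
Conditions: 30 (4 equiv), DMAP, Et3N, CH2Cl2, rt
Reagents that add atoms: none
Why: DMAP-catalysed acylation esterifies both secondary hydroxyls (C1 and C12) with the same purchased (S)-acyl group in one operation, leaves the tertiary C4 hydroxyl free, and the use of the anhydride avoids a ketene pathway that could racemise the acyl stereocentre.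

Compound list
1 | methyl (E)-geranate, methyl (2E)-3,7-dimethylocta-2,6-dienoate | COC(=O)/C=C(\C)CCC=C(C)C | starting material
2 | secondary ozonide (1,2,4-trioxolane) of the remote alkene of 1 | COC(=O)/C=C(\C)CCC1OOC(C)(C)O1 | intermediate
3 | methyl (2E)-3-methyl-6-oxohex-2-enoate | COC(=O)/C=C(\C)CCC=O | intermediate
4 | ethyl (2E)-3-iodo-2-methylprop-2-enoate | CCOC(=O)/C(C)=C/I | starting material
5 | alkenylchromium(III) dichloride from 4 (ligand omitted) | CCOC(=O)/C(C)=C/[Cr](Cl)Cl | intermediate
6 | 1-ethyl 9-methyl (2E,4R,7E)-4-hydroxy-2,7-dimethylnona-2,7-dienedioate (the carbinol is C1) | CCOC(=O)/C(C)=C/[C@H](O)CC/C(C)=C/C(=O)OC | intermediate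
7 | (4R)-TBS ether of 6 | CCOC(=O)/C(C)=C/[C@H](O[Si](C)(C)C(C)(C)C)CC/C(C)=C/C(=O)OC | intermediate
8 | (E)-crotonaldehyde | C/C=C/C=O | starting material
9 | lithium dienolate of 7 (C18 deprotonated) | CCOC(=O)/C(C)=C/[C@H](O[Si](C)(C)C(C)(C)C)CCC(=C)C=C([O-])OC.[Li+] | intermediate
10 | aldol adduct: C5 bears CO2Me and the (E)-1-hydroxybut-2-enyl group, C4=C18 methylene, 1R (C5/C6 mixture) | CCOC(=O)/C(C)=C/[C@H](O[Si](C)(C)C(C)(C)C)CCC(=C)C(C(=O)OC)C(O)/C=C/C | intermediate
11 | crotonyl β-keto ester, 1R, C5 labile | CCOC(=O)/C(C)=C/[C@H](O[Si](C)(C)C(C)(C)C)CCC(=C)C(C(=O)OC)C(=O)/C=C/C | intermediate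
12 | acyclic potassium enolate of 11 | CCOC(=O)/C(C)=C/[C@H](O[Si](C)(C)C(C)(C)C)CCC(=C)C(C(=O)OC)=C([O-])/C=C/C.[K+] | intermediate
13 | monocyclic potassium ester enolate (ring A closed; 1β-OTBS, 10β-H, C19 ester α, crotonyl β) | CCOC([O-])=C(C)[C@H]1[C@H](O[Si](C)(C)C(C)(C)C)CCC(=C)[C@]1(C(=O)OC)C(=O)/C=C/C.[K+] | intermediate
14 | bicyclic potassium 6-enolate (trans-decalin, 8β-methyl) | CCOC(=O)[C@@]1(C)[C@@H](C)C=C([O-])[C@]2(C(=O)OC)[C@@H]1[C@H](O[Si](C)(C)C(C)(C)C)CCC2=C.[K+] | intermediate
15 | trans-decalin 6-TMS enol ether: 1β-OTBS, 10β-H, 5α-CO2Me, 9α-Me, 9β-CO2Et, 8β-Me, 4-methylene | CCOC(=O)[C@@]1(C)[C@@H](C)C=C(O[Si](C)(C)C)[C@]2(C(=O)OC)[C@@H]1[C@H](O[Si](C)(C)C(C)(C)C)CCC2=C | intermediate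
16 | Δ7-en-6-one (8-methyl), other centres as in 15 | CCOC(=O)[C@@]1(C)C(C)=CC(=O)[C@]2(C(=O)OC)[C@@H]1[C@H](O[Si](C)(C)C(C)(C)C)CCC2=C | intermediate
17 | lithium 6-enolate with 8α-methyl | CCOC(=O)[C@@]1(C)[C@H](C)C=C([O-])[C@]2(C(=O)OC)[C@@H]1[C@H](O[Si](C)(C)C(C)(C)C)CCC2=C.[Li+] | intermediate
18 | saturated 6-ketone, 8α-methyl (equatorial) | CCOC(=O)[C@@]1(C)[C@H](C)CC(=O)[C@]2(C(=O)OC)[C@@H]1[C@H](O[Si](C)(C)C(C)(C)C)CCC2=C | intermediate
19 | 6α,11,19-triol, 1β-OTBS, 4-methylene | OC[C@@]1(C)[C@H](C)C[C@H](O)[C@]2(CO)[C@@H]1[C@H](O[Si](C)(C)C(C)(C)C)CCC2=C | intermediate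
20 | 4α,18-epoxy-6α,11,19-triol | OC[C@@]1(C)[C@H](C)C[C@H](O)[C@]2(CO)[C@@H]1[C@H](O[Si](C)(C)C(C)(C)C)CC[C@]2(O3)C3 | intermediate
21 | 6,19-acetonide of 20 (C11 hydroxyl free) | OC[C@@]1(C)[C@H](C)C[C@H](O4)[C@]2(COC4(C)C)[C@@H]1[C@H](O[Si](C)(C)C(C)(C)C)CC[C@]2(O3)C3 | intermediate
22 | C11 aldehyde | O=C[C@@]1(C)[C@H](C)C[C@H](O4)[C@]2(COC4(C)C)[C@@H]1[C@H](O[Si](C)(C)C(C)(C)C)CC[C@]2(O3)C3 | intermediate
23 | C11=C12 methyl enol ether (E/Z) | COC=C[C@@]1(C)[C@H](C)C[C@H](O4)[C@]2(COC4(C)C)[C@@H]1[C@H](O[Si](C)(C)C(C)(C)C)CC[C@]2(O3)C3 | intermediate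
24 | 18-chloro-4α,6α,19-trihydroxy 12-aldehyde, 1β-OTBS | O=CC[C@@]1(C)[C@H](C)C[C@H](O)[C@]2(CO)[C@@H]1[C@H](O[Si](C)(C)C(C)(C)C)CC[C@]2(O)CCl | intermediate
25 | 6α,19-diacetate of 24 | O=CC[C@@]1(C)[C@H](C)C[C@H](OC(C)=O)[C@]2(COC(C)=O)[C@@H]1[C@H](O[Si](C)(C)C(C)(C)C)CC[C@]2(O)CCl | intermediate
26 | 4-bromofuran-2(5H)-one | O=C1C=C(Br)CO1 | starting material
27 | butenolid-4-ylchromium(III) dichloride (ligand omitted) | O=C1C=C([Cr](Cl)Cl)CO1 | intermediate
28 | (12S)-carbinol with butenolide, 1β-OTBS | O[C@@H](C[C@@]1(C)[C@H](C)C[C@H](OC(C)=O)[C@]2(COC(C)=O)[C@@H]1[C@H](O[Si](C)(C)C(C)(C)C)CC[C@]2(O)CCl)C1=CC(=O)OC1 | intermediate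
29 | 1β,12S-diol | O[C@@H](C[C@@]1(C)[C@H](C)C[C@H](OC(C)=O)[C@]2(COC(C)=O)[C@@H]1[C@H](O)CC[C@]2(O)CCl)C1=CC(=O)OC1 | intermediate
30 | (S)-2-methylbutanoic anhydride | CC[C@H](C)C(=O)OC(=O)[C@@H](C)CC | starting material
31 | ajugaciliatin A | CC[C@H](C)C(=O)O[C@@H](C[C@@]1(C)[C@H](C)C[C@H](OC(C)=O)[C@]2(COC(C)=O)[C@@H]1[C@H](OC(=O)[C@@H](C)CC)CC[C@]2(O)CCl)C1=CC(=O)OC1 | target

Total step count: 18. Longest linear sequence: 18 steps (1 → 31); the partners 4, 8, 26 and 30 are purchased.

Steps most likely to fail

Step 6. Several processes could stop ring B from closing as planned.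
- The ester enolate born in the first addition may revert or be quenched by proton transfer.
- The extended enolate may react through C18 or electrocyclise across C18/C8.
- Ring B may close to the cis-decalin.

The fallback separates the two ring closures and sets out from 11. Catalytic Cs2CO3 in MeCN closes ring A only, and the adduct is protonated to the monocyclic keto diester F1, whose diastereomers can be separated. The C11 ester alone is then deprotonated with LDA at −78 °C. The kinetic ester enolate closes C8–C9 onto the crotonyl ketone, and trapping with TMSCl returns to 15.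

Step 14. Water or a liberated hydroxyl may compete with chloride at the protonated epoxide, chloride may attack C4, or the C1 silyl ether may be lost before the acetonide is gone. The fallback decouples the events and sets out from 23. LiCl and AcOH in dry THF open the epoxide by nucleophilic attack at the primary carbon, while the neighbouring oxygens are still tied up, and give the chlorohydrin acetonide enol ether F2. Aqueous oxalic acid in THF then releases the aldehyde and the diol under much weaker acid and returns to 24.

Step 16. The main risk is poor facial selectivity at C12, because the nearest stereocentre is remote and the ligand may be mismatched with the substrate. The fallback replaces stereoselective addition by stereoselective reduction and sets out from 25. The coupling with 26 is run without ligand and gives 28 together with its (12R)-epimer F3. Dess–Martin oxidation of the mixture gives the 12-ketone F4. Corey–Bakshi–Shibata reduction with the (R)-methyl oxazaborolidine and catecholborane (butenolide as the large group) returns to 28.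

Further compounds
F1 | step 6 | monocyclic keto diester (ring A closed, C9–H, C9 undefined) | CCOC(=O)C(C)[C@H]1[C@H](O[Si](C)(C)C(C)(C)C)CCC(=C)[C@]1(C(=O)OC)C(=O)/C=C/C
F2 | step 14 | chlorohydrin acetonide enol ether | COC=C[C@@]1(C)[C@H](C)C[C@H](O4)[C@]2(COC4(C)C)[C@@H]1[C@H](O[Si](C)(C)C(C)(C)C)CC[C@]2(O)CCl
F3 | step 16 | (12R)-epimer of 28 | O[C@H](C[C@@]1(C)[C@H](C)C[C@H](OC(C)=O)[C@]2(COC(C)=O)[C@@H]1[C@H](O[Si](C)(C)C(C)(C)C)CC[C@]2(O)CCl)C1=CC(=O)OC1
F4 | step 16 | 12-ketone | O=C(C[C@@]1(C)[C@H](C)C[C@H](OC(C)=O)[C@]2(COC(C)=O)[C@@H]1[C@H](O[Si](C)(C)C(C)(C)C)CC[C@]2(O)CCl)C1=CC(=O)OC1
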